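Convention: labdane numbering is used for the target and all bicyclic intermediates (ring A = C1–C5 and C10, ring B = C5–C10; C18 = the oxygen-bearing carbon on C4, C19 = the methyl on C4, C17 = the methyl on C8, C20 = the methyl on C10, C11–C16 = side chain). β is the face of the decalin that carries H-5, α the face that carries C20. The target is compound 30.

## The problem

Target 30 is an ent-labdane, (4S,5S,6R,8S,9S,10R) in labdane numbering: a trans-fused decalin whose C9 carries a 3-methylidenepent-4-enyl chain. Six stereocenters sit on the bicycle, among them two quaternary carbons (C4 with CH3 and CH2OH, C10 with CH3) and a tertiary carbinol (C8). In the chair–chair form the methyl groups C17, C19 and C20 are axial on the α face, while the CH2OH group, the C6 acetate, the C8 hydroxyl and the side chain are equatorial. Only C5 has to be bought: it can direct the alkylation that creates C10, C5 and C10 together fix the ring fusion and bias C4 when ring A is closed, and the axial methyl groups on C4 and C10 then screen the α face, so that the oxygen at C6, the epoxide oxygen at C8 and the hydrogen at C9 can all enter from the β face. The groups that limit the choice of reagents are the 2-substituted buta-1,3-diene (acid, radicals, peracids, dienophiles), which is best made last, the tertiary alcohol (elimination), the C6 acetate next to a free primary alcohol (the two hydroxyls must be told apart and acyl migration avoided) and, on the way, 2,2-disubstituted 1,3-diketones that cleave by retro-Claisen reaction. The enabling feature is that C4, with its methyl group, its CH2OH group and the neighbouring C5–H, is an isopropenyl group raised to the epoxide oxidation level, and that ring B with the methyl group on C8 is the carvone ring with its carbonyl carbon at C9. (S)-Carvone therefore supplies C4–C9, C17, C18 and C19 with C5 in the correct absolute configuration, C20 and C1–C3 come from iodomethane and acrolein, and ring A can be closed at C3–C4 by a radical made from the C4–C18 epoxide.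

## Retrosynthesis

**Diene last (30 ⇒ 29).** The C13=C16 and C14=C15 double bonds are cut, which leaves the terminal alkyne 29 and two CH2 groups to be added by ene–yne cross-metathesis. Cutting C11–C12 or C12–C13 instead would oblige a diene-bearing fragment to survive peracid, hydride and palladium steps. The alkyne is inert to all of these, and the forward reaction only has to tolerate two hydroxyl groups and an acetate in a molecule with no other alkene.

**Telling the hydroxyls apart (29 ⇒ 28 ⇒ 27).** The O18–H and O6–acetyl bonds are cut. The primary alcohol stays silylated from step 8 onward, so that in diol 27 only the secondary C6 hydroxyl can be acetylated (the tertiary C8 hydroxyl is inert). The silyl group is removed from 28 under buffered acidic fluoride, which does not move the acetyl group.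

**C8 carbinol (27 ⇒ 26 ⇒ 25).** The C7–H bond is cut and the C8–O bond retained, leading to the 7β,8β-epoxide 26 and the C7=C8 alkene 25. Adding a methyl nucleophile to a C8 ketone is the classical alternative, but the carvone ring already carries the methyl group on C8 and the carbonyl on C9, so the epoxide route fits the skeleton at hand. The forward steps need epoxidation on the β face (directed by the C6 hydroxyl and by the axial C20) and hydride attack at the less substituted C7.

**C9–H and the side chain (25 ⇒ 23 ⇒ 19 + 20).** The C9–H bond is cut with allylic transposition, giving the tertiary allylic carbonate 23, and then the C9–C11 bond is cut, giving enone 19 and the four-carbon iodide 20. Because C9 is the carvone carbonyl carbon, the chain has to enter as a nucleophile and the oxygen has to leave afterwards. Olefination of this hindered ketone or an SN2' alkylation would be the neighbours; the addition/reductive transposition pair is shorter and regenerates exactly the C7=C8 alkene that the previous disconnection needs. The forward reduction must deliver hydrogen to the more substituted allyl terminus and on the β face.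

**C6 oxygen (19 ⇒ 18 ⇒ 16 ⇒ 14).** The C6–O bond is cut. The enone of 14 is the only handle that reaches C6, through its extended silyl dienol ether 16 and photooxygenation across C6 and C9 (endoperoxide 17). This has to precede the chain addition, which consumes the enone; allylic oxidation at a later stage would not distinguish C6 from C9 and C17. The cycloaddition must take place on the β face.

**C1 oxygen (14 ⇒ 12 ⇒ 11).** A carbonyl is put back on C1. It is not present in the target, but it is what makes the ring closure regioselective, and it is removed directly after through tosylhydrazone 12, a reaction that selects the saturated ketone over the hindered enone.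

**Ring A (11 ⇒ 9), the key disconnection.** The C3–C4 bond is cut to a C4 radical and a C1 vinyl ketone, that is, to epoxy vinyl ketone 9. Cutting C1–C2 or C2–C3 (annulation logic) would require the C4 quaternary centre to exist beforehand. The C3–C4 cut creates C4 in the ring-forming step from an isopropenyl epoxide that carvone provides, and the precursor is a monocycle four steps from commerce. The forward reaction must close 6-endo at the vinyl ketone terminus, avoid the two carbonyl groups, and place the CH2O group equatorial.

**The precursor (9 ⇒ 8 ⇒ 7 ⇒ 4 + 5; 4 ⇒ 1 + 2).** The epoxide oxygen is removed (8), the vinyl ketone is taken back to the allylic alcohol 7, and the C1–C10 bond is cut by an aldol disconnection to 6-methylcarvone 4 and acrolein 5. The C10–C20 bond is cut to carvone 1 and iodomethane 2. The order methyl first, aldol second lets the larger electrophile enter anti to the isopropenyl group, which is the arrangement the trans ring fusion needs.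

## Roads not taken

**Alternative 1:** Both rings are cut at once, C5–C10 and C3–C4, to the acyclic trienoate A1. Heating or Me2AlCl would close it by an intramolecular Diels–Alder reaction to the trans-fused octalin ester A2.
- Merits: rings A and B and the centres C4, C5 and C10 arise in one step. The C4 ester is one reduction away from the CH2OH group. The C8 ketone of A2 allows the carbinol to be made by methyl addition. The C6 oxygen and a two-carbon stub of the side chain are in place before cyclization, so nothing has to be deoxygenated afterwards. In functional-group economy after ring formation this road is better than the chosen one, which spends two steps on C1 and two on C9.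
- Weak points: both reacting termini become quaternary (C10 from a diene terminus that carries an inside methyl group, C4 from an α-methyl acrylate), which slows the cycloaddition. The trans fusion and the C4 configuration rest on an endo/exo preference that is not secured. The C9 centre of A1 is α to a ketone and allylic, hence prone to epimerization and to conjugation under heat or Lewis acid. The acyclic centres C6 and C9 need their own asymmetric syntheses.
- Comparison: the chosen plan sets against this a precursor made in four steps from a chiral-pool terpene and a ring closure in which one bond forms under the control of ring stereocenters that already exist.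

**Alternative 2:** Ring B is cut at C9–C10 and C7–C8 to the but-2-ynoate ester A3 of a ring A allylic-type alcohol. Heating would give the lactone-bridged 5,8-diene A4 by an ester-tethered Diels–Alder reaction.
- Merits: the C18 oxygen serves as the tether, so C10 is set relative to C4 by geometry, regiochemistry is fixed, and C11 and C17 arrive in the cycloaddition. The C9–C11 bond is thus made more directly than in the chosen plan, where it costs an addition and a reductive transposition.
- Weak points: ester tethers prefer the unreactive s-trans form and here must close a seven-membered lactone onto a tetrasubstituted diene terminus. A4 has none of the ring B stereocenters: the trans ring fusion at C5, the C6 oxygen, the C8 carbinol and the C9 hydrogen would all have to be introduced on a skipped diene, one of whose double bonds is a tetrasubstituted unsaturated lactone. C11 has to be taken from the acid level to CH2 and extended. A3 needs an enantioselective synthesis of the C4 quaternary centre.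
- Comparison: the chosen plan starts with C5 fixed and uses the axial methyl groups to set C6, C8 and C9 one after the other.

**Alternative 3:** Ring B is cut at C9–C10 alone, to the (E)-trienol ether A5 held in shape by a di-tert-butylsilylene bridge between O6 and O18. Irradiation near 300 nm would close it by a conrotatory six-electron electrocyclization to the 5,7-dienol silylene ether A6.
- Merits: this is the most convergent road. The side chain (as a butynyl group) and the C6 oxygen (as an enol ether) are present at ring closure, and the C7=C8 bond of A6 is ready for the same epoxide/hydride sequence. After ring formation it would be shorter than the chosen plan, since neither C1 nor C9 has to be deoxygenated.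
- Weak points: the photochemical closure is reversible and competes with E/Z isomerization of the triene and, on warming, with sigmatropic hydrogen shifts. The relative configuration of C9 and C10 to C4 depends on the helical sense of the triene, which the silylene bridge biases only indirectly. The C10 terminus is tetrasubstituted. A5, with its E-configured central enol ether, is itself a demanding target.
- Comparison: the chosen plan sets against the shorter endgame a ground-state ring closure whose stereochemical course is tied to C5 and C10, and an early phase of four routine steps.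

Key step: step 5

Remark on the chemistry: (4-iodobut-1-yn-1-yl)trimethylsilane 20 is taken as a purchased reagent (it is one step from commercial 4-(trimethylsilyl)but-3-yn-1-ol). Compounds 4, 7 and 9 are carried as mixtures at centres that are erased later (C6 of 4, the carbinol carbon of 7, the epoxide carbon of 9), so their SMILES leave these centres open.

## Route

Step 1
Reactants: 1 (S)-(+)-carvone; 2 iodomethane
Product: 4 6-methylcarvone (both C6 epimers), via lithium dienolate 3 (not isolated)
Conditions: LiN(i-Pr)2, THF, −78 °C; then MeI, −78 → 0 °C
Reagents that add atoms: none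
Why: Kinetic deprotonation of the cross-conjugated enone at the α' carbon and C-methylation of the lithium dienolate (enolate alkylation); the new centre forms as a mixture and is flattened again in step 2, while C5 is untouched.

Step 2
Reactants: 4 6-methylcarvone; 5 prop-2-enal (acrolein)
Product: 7 aldol adduct (hydroxyallyl group trans to isopropenyl; both carbinol epimers), via lithium enolate 6 (not isolated)
Conditions: LiN(i-Pr)2, THF, −78 °C; then acrolein, −78 °C; AcOH quench at −78 °C
Reagents that add atoms: none
Why: A second kinetic enolization gives the tetrasubstituted enolate 6, whose lithium aldol addition to the aldehyde carbon of 5 should take place on the face opposite the neighbouring isopropenyl group, so that the new quaternary C10 carries the C1 carbon trans and the methyl group cis to it; the cold acidic quench forestalls retro-aldol cleavage and the carbinol configuration is irrelevant.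

Step 3
Reactants: 7 aldol adduct
Product: 8 vinyl ketone (2-acryloyl enone)
Conditions: Dess–Martin periodinane, NaHCO3, CH2Cl2, 0 °C → rt
Reagents that add atoms: none
Why: Dess–Martin oxidation of the secondary allylic alcohol under buffered, non-basic conditions gives the vinyl ketone; C10 is quaternary, so the 1,3-diketone can neither epimerize nor enolize between the carbonyl groups.

Step 4
Reactants: 8 vinyl ketone
Product: 9 epoxy vinyl ketone (C4–C18 epoxide; both C4 epimers)
Conditions: mCPBA, NaHCO3, CH2Cl2, 0 °C
Reagents that add atoms: 3-chloroperbenzoic acid, OOC(=O)c1cccc(Cl)c1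
Why: Prilezhaev epoxidation: the peracid attacks only the electron-rich 1,1-disubstituted alkene and leaves the two electron-poor enone double bonds; the epoxide epimers are not separated because both give the same C4 radical.

Step 5
Reactants: 9 epoxy vinyl ketone
Product: 11 hydroxy enedione (trans-decalin; C1=O, C9=O, C7=C8; 4α-CH3, 4β-CH2OH), via titanium enolate 10 (not isolated)
Conditions: Cp2TiCl2 (2.5 equiv), Zn dust, THF, rt (forms Cp2TiCl); 9 added slowly at high dilution; then 1 M aq. HCl
Reagents that add atoms: none
Why: Proposed new method: single-electron transfer from Cp2TiCl (trivalent titanium) to the epoxide cleaves the C4–O bond and gives the tertiary β-titanoxy radical at C4, the same radical from both epoxide epimers; this nucleophilic radical adds to C3, the unsubstituted terminus of the vinyl ketone, and a second Cp2TiCl reduces the resulting C2 radical to the titanium enolate 10, which is protonated on work-up. The closest known reaction types are titanocene-mediated epoxide-opening radical cyclizations onto acrylate-type acceptors and tin hydride 6-endo cyclizations onto vinyl ketones; the combination on a 1,3-diketone has not been shown. Ring A closes in the 6-endo-trig mode, which polarity matching and the formation of an α-keto radical favour over 5-exo attack at C2. C4 is the only new stereocenter: in the chair-like transition state the bulky CH2OTiCp2Cl group should take the equatorial site and the methyl group the axial site syn to C20, and the trans ring fusion follows from the trans arrangement of C1 and C4 fixed in step 2. The step needs chemoselectivity against 4-exo addition of the radical to the C1 or C9 carbonyl group and against capture of the radical by a second titanium centre; a tertiary radical is captured slowly, conjugate addition to an unhindered vinyl ketone is fast, and slow addition at high dilution supports this.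

Step 6
Reactants: 11 hydroxy enedione
Product: 12 C1 tosylhydrazone
Conditions: TsNHNH2, EtOH, AcOH (cat.), 50 °C
Reagents that add atoms: 4-methylbenzenesulfonohydrazide, Cc1ccc(cc1)S(=O)(=O)NN
Why: Hydrazone condensation at the saturated C1 ketone; the C9 carbonyl is conjugated and flanked by the quaternary C10 and the methyl-bearing C8 and should not compete.

Step 7
Reactants: 12 C1 tosylhydrazone
Product: 14 hydroxy enone (C1 = CH2), via borylated hydrazine 13 (not isolated)
Conditions: catecholborane, CHCl3, 0 °C; then NaOAc·3H2O, reflux
Reagents that add atoms: none
Why: Caglioti-type reduction in its catecholborane form: hydride adds to C=N, acetate then releases sulfinate, and the alkyl diazene loses dinitrogen to leave CH2 at C1; the cyclic enone cannot reach the s-cis geometry that catecholborane needs for conjugate reduction.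

Step 8
Reactants: 14 hydroxy enone
Product: 16 silyl dienol ether (C9–OSiMe3; C8=C9 and C6=C7; 18-OTBS), via silyl ether 15 (not isolated)
Conditions: TBSOTf (1.05 equiv), Et3N, CH2Cl2, −78 °C; then TMSOTf, −78 → 0 °C; non-aqueous work-up
Reagents that add atoms: tert-butyldimethylsilyl trifluoromethanesulfonate, CC(C)(C)[Si](C)(C)OS(=O)(=O)C(F)(F)F; trimethylsilyl trifluoromethanesulfonate, C[Si](C)(C)OS(=O)(=O)C(F)(F)F
Why: The primary alcohol is silylated first at −78 °C; soft enolization with the second silyl triflate then finds no α' hydrogen (C10 is quaternary) and removes a C6 hydrogen, giving the extended homoannular silyl dienol ether.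

Step 9
Reactants: 16 silyl dienol ether
Product: 18 6β-hydroxy enone (18-OTBS), via endoperoxide 17 (not isolated)
Conditions: O2, tetraphenylporphyrin (cat.), visible light, CH2Cl2, −78 °C; then thiourea, MeOH, −78 °C → rt
Reagents that add atoms: dioxygen, O=O
Why: Singlet oxygen adds across C6 and C9 of the cisoid ring B diene in a [4+2] cycloaddition from the β face, because the axial methyl groups on C4 and C10 cover the α face; this sets the C6–O bond β (equatorial). Thiourea reduces the O–O bond and the silyl hemiketal at C9 collapses to the enone.

Step 10
Reactants: 18 6β-hydroxy enone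
Product: 19 6β-trimethylsilyloxy enone
Conditions: TMSCl, imidazole, CH2Cl2, 0 °C
Reagents that add atoms: chlorotrimethylsilane, C[Si](C)(C)Cl
Why: Silylation of the secondary alcohol gives an ether that survives the alkyllithium at −78 °C and is later removed together with the C-silyl group.

Step 11
Reactants: 19 6β-trimethylsilyloxy enone; 20 (4-iodobut-1-yn-1-yl)trimethylsilane
Product: 23 tertiary allylic methyl carbonate (9α-OCO2Me; 9β side chain), via alkyllithium 21 (not isolated), via lithium alkoxide 22 (not isolated)
Conditions: 20, t-BuLi (2 equiv per 20), Et2O, −78 °C; then 19, −78 → −40 °C; then ClCO2Me, −78 → 0 °C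
Reagents that add atoms: methyl chloroformate, COC(Cl)=O
Why: Lithium–iodine exchange gives 21, which should add 1,2 to the hindered but non-enolizable C9 carbonyl from the β face (pseudo-axial attack, anti to the axial methyl group on the neighbouring C10); the alkoxide 22 is acylated in the flask to the tertiary allylic carbonate, and the C9 configuration is temporary.

Step 12
Reactants: 23 tertiary allylic methyl carbonate
Product: 25 allylic alcohol (C7=C8; 9β-H; 9α-but-3-ynyl; 6β-OH; 18-OTBS), via silylated alkene 24 (not isolated)
Conditions: Pd(OAc)2 (5 mol%), n-Bu3P (20 mol%), HCO2H, Et3N, THF, 50 °C; then K2CO3, MeOH, rt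
Reagents that add atoms: none
Why: Tsuji–Trost ionization followed by formate hydrogenolysis: zerovalent palladium ionizes the carbonate to a C7–C8–C9 allyl complex with the metal on the β face (anti to the leaving group and away from C20), and the formate-derived hydride passes from palladium to the more substituted terminus C9 on that face; this should give 9β-H with the side chain equatorial and move the alkene to C7=C8. Methanolysis then removes both trimethylsilyl groups and leaves the TBS ether.

Step 13
Reactants: 25 allylic alcohol
Product: 26 7β,8β-epoxide
Conditions: mCPBA, NaHCO3, CH2Cl2, 0 °C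
Reagents that add atoms: 3-chloroperbenzoic acid, OOC(=O)c1cccc(Cl)c1
Why: Henbest-type peracid epoxidation directed by the allylic C6 hydroxyl group to its own (β) face, which is also the face away from the axial C20; the terminal alkyne does not react with the peracid.

Step 14
Reactants: 26 7β,8β-epoxide
Product: 27 6β,8β-diol (8α-CH3; 18-OTBS)
Conditions: LiEt3BH, THF, 0 °C → rt; then H2O
Reagents that add atoms: none
Why: SN2 opening of the trisubstituted epoxide by LiEt3BH at the less substituted C7 leaves the oxygen on C8 with the configuration set in step 13 (8β-OH equatorial, methyl axial); alkyne and silyl ether are inert.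

Step 15
Reactants: 27 6β,8β-diol
Product: 28 6β-acetate
Conditions: Ac2O, pyridine, DMAP (cat.), CH2Cl2, 0 °C → rt
Reagents that add atoms: acetic anhydride, CC(=O)OC(C)=O
Why: DMAP-catalysed acetylation of the only accessible hydroxyl group: the primary one is silylated and the tertiary C8 hydroxyl does not acylate under these conditions.

Step 16
Reactants: 28 6β-acetate
Product: 29 alkynyl diol monoacetate (18-OH free)
Conditions: HF·pyridine, pyridine, THF, 0 °C → rt
Reagents that add atoms: none
Why: Fluoride cleavage of the primary silyl ether in buffered HF·pyridine avoids the basic conditions under which the acetyl group could migrate from O6 to O18.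

Step 17
Reactants: 29 alkynyl diol monoacetate
Product: 30 target
Conditions: ethylene (1 atm), second-generation Grubbs catalyst (H2IMes)(PCy3)Cl2Ru=CHPh (5 mol%), CH2Cl2, 40 °C
Reagents that add atoms: ethylene, C=C
Why: Ene–yne cross-metathesis of the terminal alkyne with ethylene converts the alkyne directly into the 2-substituted buta-1,3-diene; the molecule holds no other alkene, and hydroxyl and acetate groups are tolerated.

## Compound list

1 | (S)-(+)-carvone, (5S)-2-methyl-5-(prop-1-en-2-yl)cyclohex-2-en-1-one | CC1=CC[C@H](C(C)=C)CC1=O | starting material
2 | iodomethane | CI | starting material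
3 | lithium dienolate of 1 (O–Li; C1=C6 and C2=C3, carvone numbering; not isolated) | CC1=CC[C@H](C(C)=C)C=C1[O-].[Li+] | intermediate
4 | (5S)-2,6-dimethyl-5-(prop-1-en-2-yl)cyclohex-2-en-1-one (6-methylcarvone; both C6 epimers) | CC1=CC[C@H](C(C)=C)C(C)C1=O | intermediate
5 | prop-2-enal (acrolein) | C=CC=O | starting material
6 | lithium enolate of 4 (tetrasubstituted C1=C6 enolate; not isolated) | CC1=CC[C@H](C(C)=C)C(C)=C1[O-].[Li+] | intermediate
7 | 6-(1-hydroxyprop-2-en-1-yl)-2,6-dimethyl-5-(prop-1-en-2-yl)cyclohex-2-en-1-one; hydroxyallyl group trans and 6-methyl cis to the isopropenyl group; both carbinol epimers | C=CC(O)[C@@]1(C)C(=O)C(C)=CC[C@@H]1C(C)=C | intermediate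
8 | 6-acryloyl-2,6-dimethyl-5-(prop-1-en-2-yl)cyclohex-2-en-1-one; acryloyl group trans to the isopropenyl group | C=CC(=O)[C@@]1(C)C(=O)C(C)=CC[C@@H]1C(C)=C | intermediate
9 | 6-acryloyl-2,6-dimethyl-5-(2-methyloxiran-2-yl)cyclohex-2-en-1-one (C4–C18 epoxide; both epoxide epimers) | C=CC(=O)[C@@]1(C)C(=O)C(C)=CC[C@@H]1C2(C)CO2 | intermediate
10 | bis(chlorotitanocene) derivative of 11: C1–C2 enolate O–TiCp2Cl and C18 O–TiCp2Cl (not isolated) | O=C1[C@]2(C)C([O-])=CC[C@](C)(C[O-])[C@H]2CC=C1C.[Ti+4].[Ti+4].[Cl-].[Cl-].c1cc[cH-]c1.c1cc[cH-]c1.c1cc[cH-]c1.c1cc[cH-]c1 | intermediate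
11 | 5-(hydroxymethyl)-2,5,8a-trimethyl-4a,5,6,7-tetrahydro-4H-naphthalene-1,8-dione; trans-decalin with 5β-H, 10α-CH3, C1=O, C9=O, C7=C8, 4α-CH3, 4β-CH2OH | O=C1[C@]2(C)C(=O)CC[C@](C)(CO)[C@H]2CC=C1C | intermediate
12 | C1 tosylhydrazone of 11 | O=C1[C@]2(C)C(=NNS(=O)(=O)c3ccc(C)cc3)CC[C@](C)(CO)[C@H]2CC=C1C | intermediate
13 | N-(catecholboryl) tosylhydrazine at C1 with O18 catecholborate (not isolated) | O=C1[C@]2(C)C(N(NS(=O)(=O)c3ccc(C)cc3)B3Oc4ccccc4O3)CC[C@](C)(COB3Oc4ccccc4O3)[C@H]2CC=C1C | intermediate
14 | 5-(hydroxymethyl)-2,5,8a-trimethyl-4a,5,6,7,8,8a-hexahydronaphthalen-1(4H)-one; 11 with C1 = CH2 | O=C1[C@]2(C)CCC[C@](C)(CO)[C@H]2CC=C1C | intermediate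
15 | 18-O-tert-butyldimethylsilyl ether of 14 (not isolated) | O=C1[C@]2(C)CCC[C@](C)(CO[Si](C)(C)C(C)(C)C)[C@H]2CC=C1C | intermediate
16 | silyl dienol ether: C9–OSiMe3, C8=C9 and C6=C7, 18-OTBS | CC1=C(O[Si](C)(C)C)[C@]2(C)CCC[C@](C)(CO[Si](C)(C)C(C)(C)C)[C@H]2C=C1 | intermediate
17 | 6β,9β-epidioxide of 16 (O–O bridge on the β face; C9–OSiMe3 α; C7=C8; not isolated) | CC1=C[C@H]3OO[C@]1(O[Si](C)(C)C)[C@]2(C)CCC[C@](C)(CO[Si](C)(C)C(C)(C)C)[C@H]23 | intermediate
18 | 6β-hydroxy-7-en-9-one, 18-OTBS | O=C1[C@]2(C)CCC[C@](C)(CO[Si](C)(C)C(C)(C)C)[C@H]2[C@H](O)C=C1C | intermediate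
19 | 6β-trimethylsilyloxy-7-en-9-one, 18-OTBS | O=C1[C@]2(C)CCC[C@](C)(CO[Si](C)(C)C(C)(C)C)[C@H]2[C@H](O[Si](C)(C)C)C=C1C | intermediate
20 | (4-iodobut-1-yn-1-yl)trimethylsilane | C[Si](C)(C)C#CCCI | starting material
21 | [4-(trimethylsilyl)but-3-yn-1-yl]lithium (not isolated) | [Li]CCC#C[Si](C)(C)C | intermediate
22 | lithium C9 alkoxide: 9β-[4-(trimethylsilyl)but-3-ynyl], 9α-OLi, C7=C8, 6β-OSiMe3, 18-OTBS (not isolated) | C[Si](C)(C)C#CCC[C@]1([O-])[C@]2(C)CCC[C@](C)(CO[Si](C)(C)C(C)(C)C)[C@H]2[C@H](O[Si](C)(C)C)C=C1C.[Li+] | intermediate
23 | tertiary allylic methyl carbonate: 9α-OCO2Me, 9β-[4-(trimethylsilyl)but-3-ynyl], C7=C8, 6β-OSiMe3, 18-OTBS | C[Si](C)(C)C#CCC[C@]1(OC(=O)OC)[C@]2(C)CCC[C@](C)(CO[Si](C)(C)C(C)(C)C)[C@H]2[C@H](O[Si](C)(C)C)C=C1C | intermediate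
24 | 9β-H, 9α-[4-(trimethylsilyl)but-3-ynyl], C7=C8, 6β-OSiMe3, 18-OTBS (not isolated) | C[Si](C)(C)C#CCC[C@H]1[C@]2(C)CCC[C@](C)(CO[Si](C)(C)C(C)(C)C)[C@H]2[C@H](O[Si](C)(C)C)C=C1C | intermediate
25 | allylic alcohol: 9α-(but-3-ynyl), 9β-H, C7=C8, 6β-OH, 18-OTBS | C#CCC[C@H]1[C@]2(C)CCC[C@](C)(CO[Si](C)(C)C(C)(C)C)[C@H]2[C@H](O)C=C1C | intermediate
26 | 7β,8β-epoxide of 25 | C#CCC[C@H]1[C@]2(C)CCC[C@](C)(CO[Si](C)(C)C(C)(C)C)[C@H]2[C@H](O)[C@@H]3O[C@]13C | intermediate
27 | 6β,8β-diol (8α-CH3), 9α-(but-3-ynyl), 18-OTBS | C#CCC[C@H]1[C@]2(C)CCC[C@](C)(CO[Si](C)(C)C(C)(C)C)[C@H]2[C@H](O)C[C@]1(C)O | intermediate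
28 | 6β-acetate of 27 | C#CCC[C@H]1[C@]2(C)CCC[C@](C)(CO[Si](C)(C)C(C)(C)C)[C@H]2[C@H](OC(C)=O)C[C@]1(C)O | intermediate
29 | 6β-acetoxy-8β,18-diol with 9α-(but-3-ynyl) side chain | C#CCC[C@H]1[C@]2(C)CCC[C@](C)(CO)[C@H]2[C@H](OC(C)=O)C[C@]1(C)O | intermediate
30 | target, (1R,3S,4S,4aR,8S,8aS)-3-hydroxy-8-(hydroxymethyl)-3,4a,8-trimethyl-4-(3-methylidenepent-4-en-1-yl)decahydronaphthalen-1-yl acetate; (4S,5S,6R,8S,9S,10R) in labdane numbering | C=CC(=C)CC[C@H]1[C@]2(C)CCC[C@](C)(CO)[C@H]2[C@H](OC(C)=O)C[C@]1(C)O | target

## Step count and least certain steps

Total: 17 steps. Longest linear sequence: 17 steps, from 1 to 30.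

**Step 5 (key step, proposed new method).** The C4 radical may close 4-exo onto the C1 or C9 carbonyl group, or be captured by a second titanium centre and eliminated to an allylic alcohol before it cyclizes. Facial selection at C4 (CH2O equatorial versus axial) may be poor, and the electron-poor enedione may itself be reduced. The fallback uses known ionic chemistry. It sets out from 9: Lewis-acid Meinwald rearrangement of the epoxide (BF3·OEt2, CH2Cl2, −78 °C) gives the α-branched aldehyde F1. Intramolecular Michael addition of its enamine to the vinyl ketone (pyrrolidine, AcOH; 6-endo) then gives the keto aldehyde F2. Allylic strain should hold H-5 in the plane of the enamine, so the formyl carbon should end up equatorial and the methyl group axial. Selective reduction of the aldehyde (NaBH4, EtOH, −78 °C) returns to the route at 11.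

**Step 12.** Hydride may be delivered to C7 instead of C9 (tetrasubstituted alkene). Ionization of the pseudo-equatorial carbonate may be slow. If the alkyllithium in step 11 adds from the α face, the palladium may start on the wrong face and facial fidelity is lost. The fallback makes the C9–H bond by a sigmatropic hydrogen transfer that does not depend on the face of addition. It sets out from lithium alkoxide 22, which is quenched with aqueous NH4Cl to the tertiary allylic alcohol F3. Babler–Dauben oxidative transposition (pyridinium chlorochromate, [C5H5NH][CrO3Cl], CH2Cl2) gives the 8-en-7-one F4. Luche reduction (NaBH4, CeCl3·7H2O, MeOH; axial hydride attack) should give the 7α-alcohol F5. Mitsunobu displacement with 2-nitrobenzenesulfonylhydrazine (PPh3, diethyl azodicarboxylate, −30 °C) gives the 7β-sulfonylhydrazine F6, which on warming loses sulfinic acid to the allylic diazene F7. F7 transfers its hydrogen suprafacially to the β face of C9 with loss of dinitrogen and comes back to the route at 24, which is desilylated to 25 as in the second stage of step 12.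

**Step 9.** An ene-type oxygenation at the enol ether double bond (oxygen at C8) or attack on the α face may compete with the [4+2] addition, and the peroxy ketal may fragment by routes other than simple reduction. The fallback replaces the cycloaddition by a stepwise electrophilic γ-oxygenation: it sets out from 16, whose C6=C7 bond is epoxidized on the β face by mCPBA (NaHCO3, CH2Cl2, −20 °C), the classical peracid γ-hydroxylation of dienol ethers. The epoxide collapses in the flask to the enone and the fallback comes back at 18 (no new compound, F0).

**Step 14.** The hydride opening may be sluggish at C7, which lies next to the alkoxide-bearing C6, and under Lewis-acidic conditions the epoxide may open at C8 instead. The fallback makes the carbinol by radical hydration instead of epoxide reduction. It sets out from 24 (isolated before the methanolysis of step 12): Mukaiyama hydration (Co(acac)2, PhSiH3, O2, i-PrOH) should give the tertiary 8β-alcohol F8, with dioxygen trapping the C8 radical on the face away from C20. Methanolysis (K2CO3, MeOH) of both trimethylsilyl groups comes back to the route at 27.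

**Step 7.** Hydride addition to the hindered C1 hydrazone may be incomplete, and under the conditions of steps 6 and 7 the 1,3-diketone may suffer retro-Claisen cleavage. The fallback avoids nitrogen nucleophiles. It sets out from 11: ethane-1,2-dithiol and BF3·OEt2 convert the C1 ketone into the dithiolane F9, and desulfurization with deactivated Raney Ni (EtOH, rt) comes back to the route at 14.

## Further compounds

F1 | step 5 | 2-[(1R,2S)-2-acryloyl-2,4-dimethyl-3-oxocyclohex-4-en-1-yl]propanal-type aldehyde from 9 (formyl carbon C18 on C4; both C4 epimers) | C=CC(=O)[C@@]1(C)C(=O)C(C)=CC[C@@H]1C(C)C=O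
F2 | step 5 | keto aldehyde: 11 with CHO in place of CH2OH (4β-CHO, 4α-CH3) | O=C1[C@]2(C)C(=O)CC[C@](C)(C=O)[C@H]2CC=C1C
F3 | step 12 | tertiary allylic alcohol: 9α-OH, 9β-[4-(trimethylsilyl)but-3-ynyl], C7=C8, 6β-OSiMe3, 18-OTBS | C[Si](C)(C)C#CCC[C@]1(O)[C@]2(C)CCC[C@](C)(CO[Si](C)(C)C(C)(C)C)[C@H]2[C@H](O[Si](C)(C)C)C=C1C
F4 | step 12 | transposed enone: C7=O, C8=C9, side chain on C9, 6β-OSiMe3, 18-OTBS | C[Si](C)(C)C#CCCC=1[C@]2(C)CCC[C@](C)(CO[Si](C)(C)C(C)(C)C)[C@H]2[C@H](O[Si](C)(C)C)C(=O)C=1C
F5 | step 12 | 7α-alcohol of F4 | C[Si](C)(C)C#CCCC=1[C@]2(C)CCC[C@](C)(CO[Si](C)(C)C(C)(C)C)[C@H]2[C@H](O[Si](C)(C)C)[C@@H](O)C=1C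
F6 | step 12 | 7β-[N-amino-N-(2-nitrophenylsulfonyl)amino] derivative (C8=C9) | C[Si](C)(C)C#CCCC=1[C@]2(C)CCC[C@](C)(CO[Si](C)(C)C(C)(C)C)[C@H]2[C@H](O[Si](C)(C)C)[C@H](N(N)S(=O)(=O)c3ccccc3[N+](=O)[O-])C=1C
F7 | step 12 | 7β-allylic diazene (C8=C9) | C[Si](C)(C)C#CCCC=1[C@]2(C)CCC[C@](C)(CO[Si](C)(C)C(C)(C)C)[C@H]2[C@H](O[Si](C)(C)C)[C@H](N=N)C=1C
F0 | step 9 | none | none
F8 | step 14 | 8β-alcohol from 24: 8α-CH3, 6β-OSiMe3, 9α-[4-(trimethylsilyl)but-3-ynyl], 18-OTBS | C[Si](C)(C)C#CCC[C@H]1[C@]2(C)CCC[C@](C)(CO[Si](C)(C)C(C)(C)C)[C@H]2[C@H](O[Si](C)(C)C)C[C@]1(C)O
F9 | step 7 | C1 1,3-dithiolane of 11 | O=C1[C@]2(C)C3(SCCS3)CC[C@](C)(CO)[C@H]2CC=C1C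
A1 | alternative 1 | acyclic trienoate: methyl (2E)-2-methyl-4-silyloxy-6-oxo-7-substituted nona-2,8,10-trienoate type precursor | C=C/C=C(\C)[C@H](CCOCc1ccc(OC)cc1)C(=O)C[C@@H](O[Si](C)(C)C(C)(C)C)/C=C(\C)C(=O)OC
A2 | alternative 1 | trans-fused octalin ester (C1=C2, C4 ester, C6-OTBS, C8 ketone, C9 PMB-oxyethyl) | COc1ccc(COCC[C@H]2[C@]3(C)C=CC[C@](C)(C(=O)OC)[C@H]3[C@H](O[Si](C)(C)C(C)(C)C)CC2=O)cc1
A3 | alternative 2 | (1,3-dimethyl-2-vinylcyclohex-2-en-1-yl)methyl but-2-ynoate | CC#CC(=O)OC[C@@]1(C)CCCC(C)=C1C=C
A4 | alternative 2 | lactone-bridged ring B 5,8-diene | O=C1OC[C@@]2(C)CCC[C@@]3(C)C1=C(C)CC=C23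
A5 | alternative 3 | silylene-bridged (E)-trienol ether | C#CCC/C=C(\C)/C=C1/O[Si](C(C)(C)C)(C(C)(C)C)OC[C@@]2(C)CCCC(C)=C12
A6 | alternative 3 | ring B 5,7-dienol silylene ether | C#CCC[C@H]1[C@]2(C)CCC[C@](C)(CO[Si](C(C)(C)C)(C(C)(C)C)O3)C2=C3C=C1C
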